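**Strategy**

Everything rests on cutting the lower pyran ring (ring F: O1–C2–C3–C4–C4a–C8a) across C3–C4 and O1–C2. The feature used is its cis-2-aryl-3-acyloxy pattern beside the ring D oxygen: C4=C4a–C8a=O1 is an ortho-quinone methide, C2=C3 a (Z)-β-acyloxystyrene. One chiral-acid-catalysed inverse-demand oxa-Diels–Alder reaction of a salicyl alcohol with a (Z)-styryl acetate closes ring F, turns the Z geometry into the 2,3-cis pair and sets both stereocentres. A related cycloaddition of a salicylaldehyde acetal with a diaryl ether enol gallate gives the upper flavan already methoxylated at C4; 4β→8 arylation, macrolactonisation onto the lower C3 oxygen and hydrogenolysis complete the target.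

Key step: step 5

Remark: the upper flavan (rings A, C, B) carries the C4–aryl bond, the lower flavan (rings D, F, E) is joined through C8. In each of steps 5 and 12, the catalyst enantiomer that gives the (2R,3R) series is meant. The C4 configuration of 19 is drawn as 4S (methoxy trans to the ester); its 4R epimer would give the same flavan-4-yl cation in step 13 and is equally usable.

**Route**

Step 1
Reactants: 1 2,4,6-trihydroxybenzaldehyde
Product: 2 2,4-bis(benzyloxy)-6-hydroxybenzaldehyde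
Conditions: BnBr (2.05 equiv), K2CO3, DMF, rt
Reagents that add atoms: benzyl bromide, BrCc1ccccc1
Why: Williamson etherification, in which the 4-OH and one ortho OH react while the remaining OH, hydrogen-bonded to the formyl group, stays free.

Step 2
Reactants: 2 2,4-bis(benzyloxy)-6-hydroxybenzaldehyde
Product: 3 3,5-bis(benzyloxy)-2-(hydroxymethyl)phenol
Conditions: NaBH4, THF/MeOH, 0 °C; used at once
Reagents that add atoms: none
Why: Hydride reduction of the aldehyde; the electron-rich salicyl alcohol is not stored because it loses water easily.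

Step 3
Reactants: 4 3,4,5-tris(benzyloxy)benzaldehyde
Product: 5 1,2,3-tris(benzyloxy)-5-ethynylbenzene
Conditions: dimethyl (1-diazo-2-oxopropyl)phosphonate (1.3 equiv), K2CO3, MeOH/THF, rt
Reagents that add atoms: Ohira–Bestmann reagent, CC(=O)C(=[N+]=[N-])P(=O)(OC)OC
Why: Seyferth–Gilbert homologation in its Ohira–Bestmann form turns the non-enolisable aryl aldehyde into the terminal alkyne under mild base.

Step 4
Reactants: 5 1,2,3-tris(benzyloxy)-5-ethynylbenzene
Product: 6 (Z)-2-[3,4,5-tris(benzyloxy)phenyl]ethenyl acetate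
Conditions: AcOH (1.2 equiv), [RuCl2(p-cymene)]2 (1 mol%), P(4-ClC6H4)3 (3 mol%), DMAP (4 mol%), toluene, 60 °C
Reagents that add atoms: acetic acid, CC(=O)O
Why: Ruthenium-catalysed anti-Markovnikov addition of a carboxylic acid to a terminal alkyne through a vinylidene complex, which places acyloxy and aryl groups cis and so gives the (Z)-enol ester.

Step 5
Reactants: 6 (Z)-2-[3,4,5-tris(benzyloxy)phenyl]ethenyl acetate; 3 3,5-bis(benzyloxy)-2-(hydroxymethyl)phenol
Product: 8 (2R,3R)-5,7-bis(benzyloxy)-2-[3,4,5-tris(benzyloxy)phenyl]-3,4-dihydro-2H-chromen-3-yl acetate, via ortho-quinone methide 7 (not isolated)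
Conditions: 3,3′-bis(2,4,6-triisopropylphenyl)-BINOL N-triflylphosphoramide (5 mol%, antipode chosen for the 2R,3R configuration), 5 Å MS, toluene, 0 °C; 3 added over 8 h to 6 (2 equiv)
Reagents that add atoms: none
Why: Proposed new method: the acid dehydrates 3 to the ortho-quinone methide 7 and stays hydrogen-bonded to its carbonyl oxygen, and 7 reacts as a 1-oxadiene (O1=C8a–C4a=C4) with the C2=C3 bond of 6 in an asynchronous inverse-demand oxa-Diels–Alder reaction in which C4–C3 forms ahead of O1–C2. The closest known reaction type is the chiral-Brønsted-acid-catalysed [4+2] of in situ ortho-quinone methides with styrenes; new are the methide without a C4 substituent, so that both stereocentres lie on the alkene carbons, and the β-acyloxy group on the styrene. Ring F, the only ring formed, is closed in the [4π+2π] mode. C2 and C3 should come out cis because the (Z) geometry of 6 is transferred suprafacially (O1 captures the benzylic C2 before rotation), and their (2R,3R) configuration is controlled by the chiral anion, which shields one face of the bound methide. The step needs regioselectivity (C4 to the acetoxy carbon, O1 to the benzylic carbon), secured by the aryl group with its para benzyloxy substituent being a far better donor than the acyloxy group. It also needs chemoselectivity over arylation of 7 by the rings of 3 and 8, secured by slow addition of 3 to excess 6.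

Step 6
Reactants: 8 (2R,3R)-5,7-bis(benzyloxy)-2-[3,4,5-tris(benzyloxy)phenyl]-3,4-dihydro-2H-chromen-3-yl acetate
Product: 9 (2R,3R)-5,7-bis(benzyloxy)-2-[3,4,5-tris(benzyloxy)phenyl]-3,4-dihydro-2H-chromen-3-ol
Conditions: K2CO3, MeOH/THF, rt
Reagents that add atoms: none
Why: Base-catalysed methanolysis of the acetate, which leaves the benzyl ethers and both stereocentres untouched.

Step 7
Reactants: 10 methyl 3,4,5-trihydroxybenzoate (methyl gallate)
Product: 11 methyl 3,4-bis(benzyloxy)-5-hydroxybenzoate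
Conditions: BnBr (2.0 equiv), K2CO3, KI (cat.), acetone, reflux
Reagents that add atoms: benzyl bromide, BrCc1ccccc1
Why: Williamson etherification in which the most acidic 4-OH reacts first and one flanking OH second, the stoichiometry stopping the reaction at the 3,4-dibenzyl ether.

Step 8
Reactants: 4 3,4,5-tris(benzyloxy)benzaldehyde
Product: 12 3,4,5-tris(benzyloxy)-2-bromobenzaldehyde
Conditions: NBS (1.05 equiv), MeCN, 0 °C to rt, dark
Reagents that add atoms: N-bromosuccinimide, O=C1CCC(=O)N1Br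
Why: Electrophilic aromatic bromination at the only free ring position (C2 and C6 are equivalent), activated by ortho and para benzyloxy groups, while the formyl group prevents a second bromination.

Step 9
Reactants: 12 3,4,5-tris(benzyloxy)-2-bromobenzaldehyde; 11 methyl 3,4-bis(benzyloxy)-5-hydroxybenzoate
Product: 13 methyl 3,4-bis(benzyloxy)-5-[2,3,4-tris(benzyloxy)-6-formylphenoxy]benzoate
Conditions: CuI (20 mol%), N,N-dimethylglycine hydrochloride (60 mol%), Cs2CO3 (2 equiv), 1,4-dioxane, 100 °C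
Reagents that add atoms: none
Why: Ullmann-type C–O coupling with an amino acid ligand, in which the ortho formyl group assists oxidative addition and has no α-hydrogen to lose under the carbonate base.

Step 10
Reactants: 13 methyl 3,4-bis(benzyloxy)-5-[2,3,4-tris(benzyloxy)-6-formylphenoxy]benzoate
Product: 14 methyl 3,4-bis(benzyloxy)-5-[2,3,4-tris(benzyloxy)-6-ethynylphenoxy]benzoate
Conditions: dimethyl (1-diazo-2-oxopropyl)phosphonate (1.3 equiv), K2CO3, MeOH/THF, rt
Reagents that add atoms: Ohira–Bestmann reagent, CC(=O)C(=[N+]=[N-])P(=O)(OC)OC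
Why: Seyferth–Gilbert homologation (Ohira–Bestmann form) of the aryl aldehyde; the methyl ester cannot be changed by methanol.

Step 11
Reactants: 14 methyl 3,4-bis(benzyloxy)-5-[2,3,4-tris(benzyloxy)-6-ethynylphenoxy]benzoate; 15 3,4,5-tris(benzyloxy)benzoic acid
Product: 16 methyl 3,4-bis(benzyloxy)-5-[2,3,4-tris(benzyloxy)-6-{(Z)-2-[3,4,5-tris(benzyloxy)benzoyloxy]ethenyl}phenoxy]benzoate
Conditions: [RuCl2(p-cymene)]2 (1 mol%), P(4-ClC6H4)3 (3 mol%), DMAP (4 mol%), toluene, 60 °C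
Reagents that add atoms: none
Why: The same ruthenium-catalysed anti-Markovnikov, (Z)-selective addition of a carboxylic acid to a terminal alkyne as in step 4, here installing the gallate as the enol ester.

Step 12
Reactants: 16 methyl 3,4-bis(benzyloxy)-5-[2,3,4-tris(benzyloxy)-6-{(Z)-2-[3,4,5-tris(benzyloxy)benzoyloxy]ethenyl}phenoxy]benzoate; 2 2,4-bis(benzyloxy)-6-hydroxybenzaldehyde
Product: 19 (2R,3R,4S)-5,7-bis(benzyloxy)-4-methoxy-2-{3,4,5-tris(benzyloxy)-2-[2,3-bis(benzyloxy)-5-(methoxycarbonyl)phenoxy]phenyl}-3,4-dihydro-2H-chromen-3-yl 3,4,5-tris(benzyloxy)benzoate, via dimethyl acetal 17 (not isolated), via methoxy ortho-quinone methide 18 (not isolated)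
Conditions: HC(OMe)3 (3 equiv), 3,3′-bis(2,4,6-triisopropylphenyl)-BINOL N-triflylphosphoramide (10 mol%, antipode selected for 2R,3R), 5 Å MS, toluene, 0 °C to rt; 2 (1.5 equiv) added over 8 h to 16
Reagents that add atoms: trimethyl orthoformate, COC(OC)OC
Why: Proposed new method: the acid turns 2 and the orthoformate into acetal 17 and ionises it to the acid-bound (E)-methoxy ortho-quinone methide 18 (an aryl oxocarbenium ion in its protonated form), which adds as a 1-oxadiene to the (Z)-enol ester in the inverse-demand oxa-Diels–Alder manner of step 5 (closest known type: acid-mediated [4+2] of salicylaldehyde acetals with electron-rich alkenes to 4-alkoxychromans), the (Z)-alkene giving the 2,3-cis pair, the chiral anion the (2R,3R) configuration, the para benzyloxy group of the 2-aryloxy-3,4,5-tris(benzyloxy)phenyl ring directing O1 to C2, and an exo approach placing the 4-methoxy group trans to the ester.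

Step 13
Reactants: 19 (2R,3R,4S)-4-methoxyflavan gallate described in step 12; 9 (2R,3R)-5,7-bis(benzyloxy)-2-[3,4,5-tris(benzyloxy)phenyl]-3,4-dihydro-2H-chromen-3-ol
Product: 20 4β→8 dimer methyl ester (upper unit of 19 bonded through C4 (4R; trans to the C3 ester) to C8 of 9 in place of the methoxy group; lower C3–OH free)
Conditions: TMSOTf (0.3 equiv), 9 (3 equiv), CH2Cl2, −78 to −40 °C; then Et3N
Reagents that add atoms: none
Why: Lewis-acid-mediated Friedel–Crafts arylation in which TMSOTf ionises the 4-methoxy group and the flavan-4-yl cation is attacked by C8 of 9, the more nucleophilic and less hindered ring D position, anti to the C3 ester, giving the 3,4-trans (4R) configuration known for 2,3-cis flavans, while excess 9 suppresses self-condensation of 19.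

Step 14
Reactants: 20 4β→8 dimer methyl ester
Product: 21 4β→8 dimer carboxylic acid (seco acid: free CO2H on the bridging galloyl ring and free lower C3–OH)
Conditions: Me3SnOH (8 equiv), 1,2-dichloroethane, 80 °C; 0.1 M aqueous HCl work-up
Reagents that add atoms: trimethyltin hydroxide, C[Sn](C)(C)O
Why: Me3SnOH hydrolyses the unhindered methyl ester selectively under neutral conditions, leaving the hindered secondary gallate at the upper C3 and the acid-labile interflavan bond intact.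

Step 15
Reactants: 21 seco acid
Product: 22 pentadeca-O-benzyl ether of the target (16-membered macrolactone between the bridging galloyl carboxyl and the lower C3 oxygen)
Conditions: 2-methyl-6-nitrobenzoic anhydride (1.3 equiv), DMAP (3 equiv), CH2Cl2 (1 mM), rt, slow addition of 21
Reagents that add atoms: none
Why: Shiina macrolactonisation, in which the lower C3–OH attacks the unhindered aroyl carbonyl of the mixed anhydride at high dilution and closes the 16-membered ring without touching a stereocentre.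

Step 16
Reactants: 22 pentadeca-O-benzyl ether of the target
Product: 23 CNP0601265.1
Conditions: H2 (1 atm), Pd(OH)2/C, THF/MeOH/H2O, rt
Reagents that add atoms: none
Why: Hydrogenolysis of all fifteen benzyl ethers under neutral conditions, to which the two esters, the diaryl ether and the interflavan bond are stable.

**Compound list**

1 | 2,4,6-trihydroxybenzaldehyde | O=Cc1c(O)cc(O)cc1O | starting material
2 | 2,4-bis(benzyloxy)-6-hydroxybenzaldehyde | O=Cc1c(O)cc(OCc2ccccc2)cc1OCc1ccccc1 | intermediate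
3 | 3,5-bis(benzyloxy)-2-(hydroxymethyl)phenol | OCc1c(O)cc(OCc2ccccc2)cc1OCc1ccccc1 | intermediate
4 | 3,4,5-tris(benzyloxy)benzaldehyde | O=Cc1cc(OCc2ccccc2)c(OCc2ccccc2)c(OCc2ccccc2)c1 | starting material
5 | 1,2,3-tris(benzyloxy)-5-ethynylbenzene | C#Cc1cc(OCc2ccccc2)c(OCc2ccccc2)c(OCc2ccccc2)c1 | intermediate
6 | (Z)-2-[3,4,5-tris(benzyloxy)phenyl]ethenyl acetate | CC(=O)O/C=C\c1cc(OCc2ccccc2)c(OCc2ccccc2)c(OCc2ccccc2)c1 | intermediate
7 | 3,5-bis(benzyloxy)-6-methylidenecyclohexa-2,4-dien-1-one (ortho-quinone methide, not isolated) | C=C1C(=O)C=C(OCc2ccccc2)C=C1OCc1ccccc1 | intermediate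
8 | (2R,3R)-5,7-bis(benzyloxy)-2-[3,4,5-tris(benzyloxy)phenyl]-3,4-dihydro-2H-chromen-3-yl acetate (2,3-cis) | CC(=O)O[C@@H]1Cc2c(OCc3ccccc3)cc(OCc3ccccc3)cc2O[C@@H]1c1cc(OCc2ccccc2)c(OCc2ccccc2)c(OCc2ccccc2)c1 | intermediate
9 | (2R,3R)-5,7-bis(benzyloxy)-2-[3,4,5-tris(benzyloxy)phenyl]-3,4-dihydro-2H-chromen-3-ol (penta-O-benzyl-(−)-epigallocatechin) | O[C@@H]1Cc2c(OCc3ccccc3)cc(OCc3ccccc3)cc2O[C@@H]1c1cc(OCc2ccccc2)c(OCc2ccccc2)c(OCc2ccccc2)c1 | intermediate
10 | methyl 3,4,5-trihydroxybenzoate (methyl gallate) | COC(=O)c1cc(O)c(O)c(O)c1 | starting material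
11 | methyl 3,4-bis(benzyloxy)-5-hydroxybenzoate | COC(=O)c1cc(O)c(OCc2ccccc2)c(OCc2ccccc2)c1 | intermediate
12 | 3,4,5-tris(benzyloxy)-2-bromobenzaldehyde | O=Cc1cc(OCc2ccccc2)c(OCc2ccccc2)c(OCc2ccccc2)c1Br | intermediate
13 | methyl 3,4-bis(benzyloxy)-5-[2,3,4-tris(benzyloxy)-6-formylphenoxy]benzoate | COC(=O)c1cc(OCc2ccccc2)c(OCc2ccccc2)c(Oc2c(C=O)cc(OCc3ccccc3)c(OCc3ccccc3)c2OCc2ccccc2)c1 | intermediate
14 | methyl 3,4-bis(benzyloxy)-5-[2,3,4-tris(benzyloxy)-6-ethynylphenoxy]benzoate | COC(=O)c1cc(OCc2ccccc2)c(OCc2ccccc2)c(Oc2c(C#C)cc(OCc3ccccc3)c(OCc3ccccc3)c2OCc2ccccc2)c1 | intermediate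
15 | 3,4,5-tris(benzyloxy)benzoic acid | OC(=O)c1cc(OCc2ccccc2)c(OCc2ccccc2)c(OCc2ccccc2)c1 | starting material
16 | methyl 3,4-bis(benzyloxy)-5-[2,3,4-tris(benzyloxy)-6-{(Z)-2-[3,4,5-tris(benzyloxy)benzoyloxy]ethenyl}phenoxy]benzoate | COC(=O)c1cc(OCc2ccccc2)c(OCc2ccccc2)c(Oc2c(/C=C\OC(=O)c3cc(OCc4ccccc4)c(OCc4ccccc4)c(OCc4ccccc4)c3)cc(OCc3ccccc3)c(OCc3ccccc3)c2OCc2ccccc2)c1 | intermediate
17 | 3,5-bis(benzyloxy)-2-(dimethoxymethyl)phenol (dimethyl acetal of 2, not isolated) | COC(OC)c1c(O)cc(OCc2ccccc2)cc1OCc1ccccc1 | intermediate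
18 | (6E)-3,5-bis(benzyloxy)-6-(methoxymethylidene)cyclohexa-2,4-dien-1-one (methoxy ortho-quinone methide, not isolated) | CO/C=C1/C(=O)C=C(OCc2ccccc2)C=C1OCc1ccccc1 | intermediate
19 | (2R,3R,4S)-5,7-bis(benzyloxy)-4-methoxy-2-{3,4,5-tris(benzyloxy)-2-[2,3-bis(benzyloxy)-5-(methoxycarbonyl)phenoxy]phenyl}-3,4-dihydro-2H-chromen-3-yl 3,4,5-tris(benzyloxy)benzoate | O=C(O[C@@H]1[C@@H](OC)c2c(OCc3ccccc3)cc(OCc3ccccc3)cc2O[C@@H]1c1cc(OCc2ccccc2)c(OCc2ccccc2)c(OCc2ccccc2)c1Oc1cc(cc(OCc2ccccc2)c1OCc1ccccc1)C(=O)OC)c1cc(OCc2ccccc2)c(OCc2ccccc2)c(OCc2ccccc2)c1 | intermediate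
20 | 4β→8 dimer methyl ester: (2R,3R,4R) upper flavan gallate of 19 bonded at C4 to C8 of the (2R,3R) flavan-3-ol 9 | O=C(O[C@@H]1[C@@H](c4c(OCc6ccccc6)cc(OCc6ccccc6)c5C[C@@H](O)[C@@H](c6cc(OCc7ccccc7)c(OCc7ccccc7)c(OCc7ccccc7)c6)Oc45)c2c(OCc3ccccc3)cc(OCc3ccccc3)cc2O[C@@H]1c1cc(OCc2ccccc2)c(OCc2ccccc2)c(OCc2ccccc2)c1Oc1cc(cc(OCc2ccccc2)c1OCc1ccccc1)C(=O)OC)c1cc(OCc2ccccc2)c(OCc2ccccc2)c(OCc2ccccc2)c1 | intermediate
21 | seco acid: 20 with CO2H in place of CO2CH3 | O=C(O[C@@H]1[C@@H](c4c(OCc6ccccc6)cc(OCc6ccccc6)c5C[C@@H](O)[C@@H](c6cc(OCc7ccccc7)c(OCc7ccccc7)c(OCc7ccccc7)c6)Oc45)c2c(OCc3ccccc3)cc(OCc3ccccc3)cc2O[C@@H]1c1cc(OCc2ccccc2)c(OCc2ccccc2)c(OCc2ccccc2)c1Oc1cc(cc(OCc2ccccc2)c1OCc1ccccc1)C(=O)O)c1cc(OCc2ccccc2)c(OCc2ccccc2)c(OCc2ccccc2)c1 | intermediate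
22 | pentadeca-O-benzyl ether of 23 (16-membered macrolactone; upper 2R,3R,4R; lower 2R,3R) | O=C(O[C@@H]1[C@@H]2c3c(OCc4ccccc4)cc(OCc4ccccc4)cc3O[C@@H]1c1cc(OCc3ccccc3)c(OCc3ccccc3)c(OCc3ccccc3)c1Oc1cc(cc(OCc3ccccc3)c1OCc1ccccc1)C(=O)O[C@@H]1Cc3c(OCc4ccccc4)cc(OCc4ccccc4)c2c3O[C@@H]1c1cc(OCc2ccccc2)c(OCc2ccccc2)c(OCc2ccccc2)c1)c1cc(OCc2ccccc2)c(OCc2ccccc2)c(OCc2ccccc2)c1 | intermediate
23 | CNP0601265.1 | O=C(O[C@@H]1[C@@H]2c3c(O)cc(O)cc3O[C@@H]1c1cc(O)c(O)c(O)c1Oc1cc(cc(O)c1O)C(=O)O[C@@H]1Cc3c(O)cc(O)c2c3O[C@@H]1c1cc(O)c(O)c(O)c1)c1cc(O)c(O)c(O)c1 | target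

**Summary**

Total step count: 16. Longest linear sequence: 9 steps (steps 8, 9, 10, 11, 12, 13, 14, 15, 16 from aldehyde 4).

Steps most likely to fail:

1. Step 5. The catalyst may discriminate the alkene faces poorly, or the acid-activated methide may be captured by the electron-rich rings of 3 and 8 (Friedel–Crafts alkylation) before it cycloadds. The fallback sets out from 3 and 6 and comes back at 9. Without acid, 3 is heated with excess 6 (o-xylene, 140 °C), so that the neutral methide reacts in the known thermal hetero-Diels–Alder manner. This should give the racemic cis acetate, that is 8 together with the (2S,3S)-acetate F1. Methanolysis (K2CO3, MeOH) gives the racemic alcohol, 9 together with the (2S,3S)-alcohol F2. Preparative chromatography on a chiral stationary phase (cellulose tris(3,5-dimethylphenylcarbamate)) then delivers 9.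

2. Step 12. The donor-stabilised methoxy methide may be too weak an electrophile for the enol ester, enantiofacial control may be lost with the large dienophile, or the 4-methoxy product may ionise under the acid and arylate. The fallback sets out from 16 and 3 and comes back at 20. Without acid and without orthoformate, 3 is heated with 16 (o-xylene, 140 °C) in the known thermal hetero-Diels–Alder manner. This should give the racemic C4-unsubstituted flavan gallate, that is the (2R,3R)-flavan gallate F3 together with the (2S,3S)-flavan gallate F4. The known benzylic oxidation with DDQ and 2-ethoxyethanol (CH2Cl2, rt) then gives the (2R,3R,4S)-4-(2-ethoxyethoxy) ether F5 together with the (2S,3S,4R)-4-(2-ethoxyethoxy) ether F6. Coupling of this racemate with enantiopure 9 under the conditions of step 13 gives 20 and the diastereomeric dimer F7, which are separated by chromatography.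

3. Step 15. Ring closure at the hindered axial C3 hydroxyl may be slower than intermolecular acylation, so that oligomers form. The fallback reverses the order of the two ring-forming bonds; it sets out from 19 and 9 and comes back at 22. Me3SnOH (1,2-dichloroethane, 80 °C) converts 19 into the 4-methoxy carboxylic acid F8. EDC·HCl/DMAP esterifies F8 with the C3 hydroxyl of 9 to the open-chain ester F9. TMSOTf at high dilution (CH2Cl2, −40 °C) then ionises C4 and closes the 16-membered ring by intramolecular C4→C8 arylation, giving 22.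

Further compounds

F1 | step 5 | (2S,3S)-5,7-bis(benzyloxy)-2-[3,4,5-tris(benzyloxy)phenyl]-3,4-dihydro-2H-chromen-3-yl acetate (enantiomer of 8) | CC(=O)O[C@H]1Cc2c(OCc3ccccc3)cc(OCc3ccccc3)cc2O[C@H]1c1cc(OCc2ccccc2)c(OCc2ccccc2)c(OCc2ccccc2)c1
F2 | step 5 | (2S,3S)-5,7-bis(benzyloxy)-2-[3,4,5-tris(benzyloxy)phenyl]-3,4-dihydro-2H-chromen-3-ol (enantiomer of 9) | O[C@H]1Cc2c(OCc3ccccc3)cc(OCc3ccccc3)cc2O[C@H]1c1cc(OCc2ccccc2)c(OCc2ccccc2)c(OCc2ccccc2)c1
F3 | step 12 | (2R,3R)-5,7-bis(benzyloxy)-2-{3,4,5-tris(benzyloxy)-2-[2,3-bis(benzyloxy)-5-(methoxycarbonyl)phenoxy]phenyl}-3,4-dihydro-2H-chromen-3-yl 3,4,5-tris(benzyloxy)benzoate | O=C(O[C@@H]1Cc2c(OCc3ccccc3)cc(OCc3ccccc3)cc2O[C@@H]1c1cc(OCc2ccccc2)c(OCc2ccccc2)c(OCc2ccccc2)c1Oc1cc(cc(OCc2ccccc2)c1OCc1ccccc1)C(=O)OC)c1cc(OCc2ccccc2)c(OCc2ccccc2)c(OCc2ccccc2)c1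
F4 | step 12 | (2S,3S)-enantiomer of F3 | O=C(O[C@H]1Cc2c(OCc3ccccc3)cc(OCc3ccccc3)cc2O[C@H]1c1cc(OCc2ccccc2)c(OCc2ccccc2)c(OCc2ccccc2)c1Oc1cc(cc(OCc2ccccc2)c1OCc1ccccc1)C(=O)OC)c1cc(OCc2ccccc2)c(OCc2ccccc2)c(OCc2ccccc2)c1
F5 | step 12 | (2R,3R,4S)-4-(2-ethoxyethoxy) derivative of F3 | O=C(O[C@@H]1[C@@H](OCCOCC)c2c(OCc3ccccc3)cc(OCc3ccccc3)cc2O[C@@H]1c1cc(OCc2ccccc2)c(OCc2ccccc2)c(OCc2ccccc2)c1Oc1cc(cc(OCc2ccccc2)c1OCc1ccccc1)C(=O)OC)c1cc(OCc2ccccc2)c(OCc2ccccc2)c(OCc2ccccc2)c1
F6 | step 12 | (2S,3S,4R)-enantiomer of F5 | O=C(O[C@H]1[C@H](OCCOCC)c2c(OCc3ccccc3)cc(OCc3ccccc3)cc2O[C@H]1c1cc(OCc2ccccc2)c(OCc2ccccc2)c(OCc2ccccc2)c1Oc1cc(cc(OCc2ccccc2)c1OCc1ccccc1)C(=O)OC)c1cc(OCc2ccccc2)c(OCc2ccccc2)c(OCc2ccccc2)c1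
F7 | step 12 | diastereomer of 20 with (2S,3S,4S) upper unit and (2R,3R) lower unit | O=C(O[C@H]1[C@H](c4c(OCc6ccccc6)cc(OCc6ccccc6)c5C[C@@H](O)[C@@H](c6cc(OCc7ccccc7)c(OCc7ccccc7)c(OCc7ccccc7)c6)Oc45)c2c(OCc3ccccc3)cc(OCc3ccccc3)cc2O[C@H]1c1cc(OCc2ccccc2)c(OCc2ccccc2)c(OCc2ccccc2)c1Oc1cc(cc(OCc2ccccc2)c1OCc1ccccc1)C(=O)OC)c1cc(OCc2ccccc2)c(OCc2ccccc2)c(OCc2ccccc2)c1
F8 | step 15 | carboxylic acid of 19 (CO2H in place of CO2CH3, 4-methoxy group kept) | O=C(O[C@@H]1[C@@H](OC)c2c(OCc3ccccc3)cc(OCc3ccccc3)cc2O[C@@H]1c1cc(OCc2ccccc2)c(OCc2ccccc2)c(OCc2ccccc2)c1Oc1cc(cc(OCc2ccccc2)c1OCc1ccccc1)C(=O)O)c1cc(OCc2ccccc2)c(OCc2ccccc2)c(OCc2ccccc2)c1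
F9 | step 15 | ester of F8 with the C3 hydroxyl of 9 (open-chain precursor of 22, C4–C8 bond not yet formed) | O=C(O[C@@H]1[C@@H](OC)c2c(OCc3ccccc3)cc(OCc3ccccc3)cc2O[C@@H]1c1cc(OCc2ccccc2)c(OCc2ccccc2)c(OCc2ccccc2)c1Oc1cc(cc(OCc2ccccc2)c1OCc1ccccc1)C(=O)O[C@@H]1Cc2c(OCc3ccccc3)cc(OCc3ccccc3)cc2O[C@@H]1c1cc(OCc2ccccc2)c(OCc2ccccc2)c(OCc2ccccc2)c1)c1cc(OCc2ccccc2)c(OCc2ccccc2)c(OCc2ccccc2)c1
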